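**Retrosynthetic overview**
1. The cyclohexene of the acyl half is closed last, by a catalyst-controlled Diels–Alder reaction of methyl vinyl ketone (acetyl = latent isopropyl) with the terminal diene of a triene ester already attached to the finished lactone half; methylenation, hydrogenation and global desilylation follow.
2. Enabling feature: in that ring (C-1 = CH with the acrylate arm, C-2=C-3 with CH2OH on C-3, C-4, C-5, C-6 = CH–iPr) the isopropyl carbon C-6 is vicinal and cis to C-1 and 1,4 to C-3, which is the endo "ortho/para" pattern of a [4+2] adduct of a 1-alkenyl-3-(oxymethyl)buta-1,3-diene (C-1 to C-4) with an acyl ethylene (C-5, C-6).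
3. The triene acid (from 2-bromoallyl alcohol, acrolein and an α-(silyloxymethyl) Wittig reagent) is attached by carboxylate opening of a spiro-epoxide, which also releases the tertiary alcohol.
4. Lactone half: organocatalytic (S)-cryptone, then a Diels–Alder reaction with a 2-silyloxybutadiene (three stereocentres), a Corey–Chaykovsky epoxide (fourth stereocentre), conversion of the auxiliary carbocycle into a dienoate, ozonolysis and lactonisation.
5. Ring order: cyclohexane of the lactone half (with a temporary carbocycle that is cleaved again), then the seven-membered lactone, then the cyclohexene of the acyl half.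

Key step: step 18

Assumption (step 18): methyl vinyl ketone is taken to bind the oxazaborolidinium ion in the s-trans, α-C–H···O mode established for acrylates and cyclic enones, under which the (S)-catalyst exposes the Si face of the α-carbon; if the opposite sense were found, the enantiomeric catalyst would be used.
Remark: as written, the target has isopropyl and side chain cis on the cyclohexene and trans on the cyclohexane of the lactone half; both are built as written.

**Route**

Step 1
Reactants: 1 3-methylbutanal; 2 methyl vinyl ketone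
Product: 4 (4S)-4-(propan-2-yl)cyclohex-2-en-1-one [(S)-cryptone], via keto aldehyde 3 (not isolated)
Conditions: (S)-2-[methoxy(diphenyl)methyl]pyrrolidine (5 mol %), ethyl 3,4-dihydroxybenzoate (20 mol %), neat, 4 °C; then KOH (10 mol %), Bu4NOH (cat.), Et2O/THF/H2O, reflux
Reagents that add atoms: none
Why: Enamine-catalysed Michael addition (MVK adds to the enamine face anti to the diaryl(methoxy)methyl group, which should give the (S)-aldehyde) followed by intramolecular aldol condensation, i.e. an organocatalytic Robinson-type annulation.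

Step 2
Reactants: 2 methyl vinyl ketone
Product: 5 2-[(tert-butyldimethylsilyl)oxy]buta-1,3-diene
Conditions: TBSOTf, Et3N, Et2O, 0 °C
Reagents that add atoms: tert-butyldimethylsilyl triflate CC(C)(C)[Si](C)(C)OS(=O)(=O)C(F)(F)F
Why: Soft enolisation and O-silylation of the enone (silyl enol ether formation) gives the 2-silyloxydiene; no stereocentre is involved.

Step 3
Reactants: 4 (S)-cryptone; 5 2-silyloxydiene
Product: 6 (4S,4aS,8aS)-6-[(tert-butyldimethylsilyl)oxy]-4-(propan-2-yl)-3,4,4a,5,8,8a-hexahydronaphthalen-1(2H)-one (cis-fused)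
Conditions: Tf2NH (5 mol %), CH2Cl2, −78 → −40 °C; Et3N quench
Reagents that add atoms: none
Why: Triflimide (silylium)-catalysed Diels–Alder reaction of a cyclohexenone with a 2-silyloxydiene: "para" regiochemistry, addition to the enone face anti to the neighbouring isopropyl group and suprafacial addition (cis ring fusion) let the existing stereocentre set both new ones.

Step 4
Reactants: 6 cis-fused ketone
Product: 7 spiro-epoxide of 6 (oxirane O cis, oxirane CH2 trans to the C-8a–C-8 bond)
Conditions: Me3S+ I−, n-BuLi, THF, −10 °C; then 6, −10 → 0 °C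
Reagents that add atoms: trimethylsulfonium iodide C[S+](C)C.[I-]
Why: Corey–Chaykovsky epoxidation; the sulfonium ylide should add irreversibly from the convex face of the cis-fused bicycle (axial attack, anti to the axial ring-fusion C–C bond), which puts the new CH2 trans and the oxygen cis to that bond.

Step 5
Reactants: 7 spiro-epoxide silyl enol ether
Product: 8 epoxy enone (C-6 ketone, C-7=C-8 alkene)
Conditions: Pd(OAc)2 (1.1 equiv), MeCN, 23 °C
Reagents that add atoms: none
Why: Saegusa–Ito oxidation: the oxa-π-allyl palladium intermediate can only β-hydride-eliminate toward the CH2 next to the ring fusion, so the enone forms regiospecifically and the epoxide and stereocentres are untouched.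

Step 6
Reactants: 8 epoxy enone
Product: 9 dienyl triflate (C-6 OTf; C-5=C-6 and C-7=C-8 alkenes)
Conditions: KN(SiMe3)2, THF, −78 °C; then PhNTf2, −78 → 0 °C
Reagents that add atoms: N-phenylbis(trifluoromethanesulfonimide) O=S(=O)(N(c1ccccc1)S(=O)(=O)C(F)(F)F)C(F)(F)F
Why: Kinetic α'-deprotonation of the enone (cross-conjugated dienolate) and O-triflation; the only α'-hydrogens sit on the CH2 next to the other ring-fusion carbon.

Step 7
Reactants: 9 dienyl triflate
Product: 10 2-(trimethylsilyl)ethyl dienoate
Conditions: Pd(OAc)2 (5 mol %), dppp (5 mol %), CO (1 atm), Me3SiCH2CH2OH (5 equiv), Et3N, DMF, 50 °C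
Reagents that add atoms: carbon monoxide [C-]#[O+]; 2-(trimethylsilyl)ethanol C[Si](C)(C)CCO
Why: Palladium-catalysed alkoxycarbonylation of an enol triflate (oxidative addition, CO insertion, alcoholysis) installs the future carboxylic acid as a fluoride-labile ester.

Step 8
Reactants: 10 dienoate
Product: 12 hydroxy aldehyde with (E)-2-(hydroxymethyl)acrylate arm, via dialdehyde 11 (not isolated)
Conditions: O3, CH2Cl2/MeOH (4:1), −78 °C (Sudan Red 7B end point); Me2S, −78 → 0 °C; then CeCl3·7H2O, NaBH4, −78 → −40 °C
Reagents that add atoms: ozone [O-][O+]=O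
Why: Chemoselective ozonolysis of the electron-richer disubstituted alkene of the cross-conjugated dienoate, then Luche reduction, which should reduce the conjugated formyl group 1,2 while the saturated aldehyde is masked as its hemiacetal; the alkene geometry (CH2OH cis to the ring carbon) is inherited from the ring.

Step 9
Reactants: 12 hydroxy aldehyde
Product: 13 hydroxy acid
Conditions: NaClO2, NaH2PO4, 2-methyl-2-butene, t-BuOH/H2O, 0 → 23 °C
Reagents that add atoms: sodium chlorite [Na+].[O-]Cl=O
Why: Pinnick oxidation converts the aldehyde into the acid without touching the allylic alcohol, the buffered epoxide or the α-stereocentre.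

Step 10
Reactants: 13 hydroxy acid
Product: 14 cis-fused epoxy lactone
Conditions: 2,4,6-Cl3C6H2COCl, Et3N, THF, 23 °C; then DMAP, toluene (2 mM), 50 °C
Reagents that add atoms: none
Why: Yamaguchi lactonisation: the mixed anhydride is attacked by the cis-disposed allylic alcohol to close the seven-membered lactone, the cis ring fusion being already fixed.

Step 11
Reactants: 15 2-bromoprop-2-en-1-ol
Product: 16 2-bromoallyl tert-butyldimethylsilyl ether
Conditions: TBSCl, imidazole, CH2Cl2, 0 → 23 °C
Reagents that add atoms: tert-butyldimethylsilyl chloride CC(C)(C)[Si](C)(C)Cl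
Why: Standard silylation of a primary alcohol.

Step 12
Reactants: 16 vinyl bromide; 17 acrolein
Product: 18 (2E)-4-{[(tert-butyldimethylsilyl)oxy]methyl}penta-2,4-dienal
Conditions: Pd(OAc)2 (5 mol %), Bu4NCl, NaHCO3, DMF, 40 °C
Reagents that add atoms: none
Why: Heck reaction under ligand-free phase-transfer conditions: syn carbopalladation at the β-carbon of acrolein and syn β-hydride elimination should give the (E)-dienal.

Step 13
Reactants: 19 ethyl (triphenylphosphoranylidene)acetate (2 equiv); 20 (triisopropylsiloxy)methyl chloride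
Product: 22 ethyl 2-(triphenylphosphoranylidene)-3-[(triisopropylsilyl)oxy]propanoate, via phosphonium chloride 21 (not isolated)
Conditions: CH2Cl2, 0 → 23 °C; the precipitated phosphonium chloride is filtered off
Reagents that add atoms: none
Why: C-alkylation of an ester-stabilised ylide by a reactive α-chloro ether, followed by transylidation with the second equivalent of 19.

Step 14
Reactants: 18 dienal; 22 ylide
Product: 23 ethyl (2E,4E)-6-{[(tert-butyldimethylsilyl)oxy]methyl}-2-{[(triisopropylsilyl)oxy]methyl}hepta-2,4,6-trienoate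
Conditions: toluene, 60 °C
Reagents that add atoms: none
Why: Wittig reaction of an α-substituted stabilised ylide, expected to be highly (E)-selective (ester trans to the dienyl group) as with the α-methyl analogue.

Step 15
Reactants: 23 ethyl trienoate
Product: 24 (2E,4E)-trienoic acid
Conditions: LiOH·H2O, THF/MeOH/H2O, 23 °C; then 1 M HCl to pH 4, 0 °C
Reagents that add atoms: lithium hydroxide [Li+].[OH-]
Why: Saponification; the silyl ethers and the triene are stable to hydroxide at room temperature.

Step 16
Reactants: 14 epoxy lactone; 24 trienoic acid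
Product: 25 hydroxy triene ester (tertiary OH, primary ester)
Conditions: Cs2CO3 (0.3 equiv), BHT (cat.), DMF, 65 °C, acid 24 in slight excess
Reagents that add atoms: none
Why: SN2 opening of the 2,2-disubstituted epoxide by the caesium carboxylate at its CH2 group (retention at the quaternary carbon, so the configuration from step 4 is kept); the acid/carboxylate buffer protonates the alkoxide and should suppress retro-aldol cleavage and acyl migration.

Step 17
Reactants: 25 hydroxy triene ester
Product: 26 triethylsilyl ether of 25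
Conditions: TESOTf, 2,6-lutidine, CH2Cl2, −78 → 0 °C
Reagents that add atoms: triethylsilyl triflate CC[Si](CC)(CC)OS(=O)(=O)C(F)(F)F
Why: Silylation of the hindered tertiary alcohol with a silyl triflate, so that no free hydroxyl binds the Lewis acid of step 18.

Step 18
Reactants: 26 triene ester; 2 methyl vinyl ketone
Product: 27 Diels–Alder adduct with a (1R,6R)-6-acetyl-3-(silyloxymethyl)cyclohex-2-en-1-yl ring (acetyl cis to the acrylate arm)
Conditions: (S)-3,3-diphenyl-1-(o-tolyl)tetrahydro-1H,3H-pyrrolo[1,2-c][1,3,2]oxazaborole (20 mol %), Tf2NH (18 mol %), CH2Cl2, −78 → −40 °C, dienophile in excess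
Reagents that add atoms: none
Why: The s-cis terminal 1,3-diene of 26 (carrying CH2OTBS on its inner carbon) undergoes a concerted, asynchronous normal-demand [4+2] cycloaddition with MVK activated at its carbonyl by the chiral oxazaborolidinium ion; the closest known reaction type is the cationic-oxazaborolidine-catalysed enantioselective Diels–Alder reaction of acrylates and enones with 2- and 1,3-substituted butadienes. The cyclohexene is closed by intermolecular cycloaddition, two σ-bonds forming in one step (diene CH2 terminus to the β-carbon of MVK, substituted terminus to the α-carbon) with the ring C=C arising between the two inner diene carbons. The acetyl-bearing stereocentre is controlled by the catalyst, which shields one face of the bound s-trans enone so that the diene adds to the Si face of its α-carbon, and the side-chain-bearing stereocentre follows from the endo transition state with the (E)-alkenyl substituent pointing outward, which gives the cis relationship. The step needs regioselectivity, secured because both diene substituents make the unsubstituted CH2 terminus the nucleophilic one, so the acetyl carbon ends up next to the side-chain carbon and 1,4 to the CH2OTBS-bearing carbon. It needs site selectivity, secured because the other diene unit of the trienoate ends in a fully substituted, ester-bearing carbon that cannot reach a reactive s-cis geometry and the trisubstituted acrylates of 26 are inert as dienophiles. It needs facial selectivity without help from the remote stereocentres of the lactone half, which is why catalyst control is used.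

Step 19
Reactants: 27 methyl ketone
Product: 28 isopropenyl compound
Conditions: Zn, CH2Br2, TiCl4, THF/CH2Cl2, 0 → 23 °C
Reagents that add atoms: dibromomethane BrCBr
Why: Takai–Lombardo methylenation: the non-basic zinc–titanium methylene reagent should convert the ketone without enolising the adjacent cis stereocentre and without touching esters, lactone or silyl ethers.

Step 20
Reactants: 28 isopropenyl compound
Product: 29 fully protected target (isopropyl)
Conditions: H2 (1 atm), RhCl(PPh3)3 (10 mol %), benzene, 23 °C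
Reagents that add atoms: none
Why: Homogeneous hydrogenation with RhCl(PPh3)3 reduces only the 1,1-disubstituted alkene (as in carvone to carvotanacetone); the trisubstituted ring alkene and the two conjugated trisubstituted alkenes should remain, and no new stereocentre forms.

Step 21
Reactants: 29 fully protected target
Product: 30 target
Conditions: Bu4NF, AcOH (1:1), THF/DMF, 0 → 35 °C; pH 4 buffer work-up
Reagents that add atoms: none
Why: Fluoride-induced global desilylation: the three silyl ethers are cleaved and the 2-(trimethylsilyl)ethyl ester fragments to the acid; acetic acid keeps the tertiary alkoxide protonated, which should prevent retro-aldol cleavage and acyl migration.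

**Compound list** (configurations not spelled out in a name are those of the SMILES)

1 | 3-methylbutanal (isovaleraldehyde) | CC(C)CC=O | starting material
2 | but-3-en-2-one (methyl vinyl ketone) | CC(=O)C=C | starting material
3 | (2S)-5-oxo-2-(propan-2-yl)hexanal | CC(C)[C@H](CCC(C)=O)C=O | intermediate
4 | (4S)-4-(propan-2-yl)cyclohex-2-en-1-one, (S)-cryptone | CC(C)[C@@H]1CCC(=O)C=C1 | intermediate
5 | 2-[(tert-butyldimethylsilyl)oxy]buta-1,3-diene | C=CC(=C)O[Si](C)(C)C(C)(C)C | intermediate
6 | (4S,4aS,8aS)-6-[(tert-butyldimethylsilyl)oxy]-4-(propan-2-yl)-3,4,4a,5,8,8a-hexahydronaphthalen-1(2H)-one, cis-fused, isopropyl trans to the C4a–C5 bond | CC(C)[C@@H]1CCC(=O)[C@H]2CC=C(O[Si](C)(C)C(C)(C)C)C[C@@H]12 | intermediate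
7 | spiro-epoxide of 6 at C-1 (oxirane O cis, oxirane CH2 trans to the C8a–C8 bond) | CC(C)[C@@H]1CC[C@]3(CO3)[C@H]2CC=C(O[Si](C)(C)C(C)(C)C)C[C@@H]12 | intermediate
8 | epoxy enone (7 with C-6 ketone and C-7=C-8 alkene) | CC(C)[C@@H]1CC[C@]3(CO3)[C@H]2C=CC(=O)C[C@@H]12 | intermediate
9 | dienyl triflate (C-6 OTf, C-5=C-6 and C-7=C-8 alkenes) | CC(C)[C@@H]1CC[C@]3(CO3)[C@H]2C=CC(OS(=O)(=O)C(F)(F)F)=C[C@@H]12 | intermediate
10 | 2-(trimethylsilyl)ethyl dienoate (9 with CO2CH2CH2SiMe3 in place of OTf) | CC(C)[C@@H]1CC[C@]3(CO3)[C@H]2C=CC(C(=O)OCC[Si](C)(C)C)=C[C@@H]12 | intermediate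
11 | 2-(trimethylsilyl)ethyl (2E)-2-formyl-3-[4-formyl-6-(propan-2-yl)-1-oxaspiro[2.5]octan-5-yl]prop-2-enoate (4,5-cis, 5,6-trans, oxirane O cis to the 4-formyl group) | CC(C)[C@@H]1CC[C@]3(CO3)[C@@H](C=O)[C@H]1/C=C(\C=O)C(=O)OCC[Si](C)(C)C | intermediate
12 | 2-(trimethylsilyl)ethyl (2E)-3-[4-formyl-6-(propan-2-yl)-1-oxaspiro[2.5]octan-5-yl]-2-(hydroxymethyl)prop-2-enoate (configuration as 11) | CC(C)[C@@H]1CC[C@]3(CO3)[C@@H](C=O)[C@H]1/C=C(\CO)C(=O)OCC[Si](C)(C)C | intermediate
13 | 5-{(1E)-2-(hydroxymethyl)-3-oxo-3-[2-(trimethylsilyl)ethoxy]prop-1-en-1-yl}-6-(propan-2-yl)-1-oxaspiro[2.5]octane-4-carboxylic acid (configuration as 11) | CC(C)[C@@H]1CC[C@]3(CO3)[C@@H](C(=O)O)[C@H]1/C=C(\CO)C(=O)OCC[Si](C)(C)C | intermediate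
14 | 2-(trimethylsilyl)ethyl 1-oxo-6-(propan-2-yl)-1,3,5a,6,7,8-hexahydro-9aH-spiro[2-benzoxepine-9,2'-oxirane]-4-carboxylate (H-5a/H-9a cis, isopropyl trans to the C5a–C5 bond, oxirane O cis to the lactone carbonyl branch) | CC(C)[C@@H]1CC[C@]3(CO3)[C@H]2C(=O)OCC(C(=O)OCC[Si](C)(C)C)=C[C@@H]12 | intermediate
15 | 2-bromoprop-2-en-1-ol | C=C(Br)CO | starting material
16 | [(2-bromoprop-2-en-1-yl)oxy](tert-butyl)dimethylsilane | C=C(Br)CO[Si](C)(C)C(C)(C)C | intermediate
17 | prop-2-enal (acrolein) | C=CC=O | starting material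
18 | (2E)-4-{[(tert-butyldimethylsilyl)oxy]methyl}penta-2,4-dienal | C=C(CO[Si](C)(C)C(C)(C)C)/C=C/C=O | intermediate
19 | ethyl (triphenylphosphoranylidene)acetate | CCOC(=O)C=P(c1ccccc1)(c1ccccc1)c1ccccc1 | starting material
20 | (chloromethoxy)tri(propan-2-yl)silane, (triisopropylsiloxy)methyl chloride | ClCO[Si](C(C)C)(C(C)C)C(C)C | starting material
21 | {1-ethoxy-1-oxo-3-[(triisopropylsilyl)oxy]propan-2-yl}triphenylphosphonium chloride | CCOC(=O)C(CO[Si](C(C)C)(C(C)C)C(C)C)[P+](c1ccccc1)(c1ccccc1)c1ccccc1.[Cl-] | intermediate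
22 | ethyl 2-(triphenylphosphoranylidene)-3-[(triisopropylsilyl)oxy]propanoate | CCOC(=O)C(CO[Si](C(C)C)(C(C)C)C(C)C)=P(c1ccccc1)(c1ccccc1)c1ccccc1 | intermediate
23 | ethyl (2E,4E)-6-{[(tert-butyldimethylsilyl)oxy]methyl}-2-{[(triisopropylsilyl)oxy]methyl}hepta-2,4,6-trienoate | CCOC(=O)/C(CO[Si](C(C)C)(C(C)C)C(C)C)=C/C=C/C(=C)CO[Si](C)(C)C(C)(C)C | intermediate
24 | (2E,4E)-6-{[(tert-butyldimethylsilyl)oxy]methyl}-2-{[(triisopropylsilyl)oxy]methyl}hepta-2,4,6-trienoic acid | OC(=O)/C(CO[Si](C(C)C)(C(C)C)C(C)C)=C/C=C/C(=C)CO[Si](C)(C)C(C)(C)C | intermediate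
25 | 2-(trimethylsilyl)ethyl (5aR,6S,9R,9aS)-9-hydroxy-1-oxo-6-(propan-2-yl)-9-{[(trienoyl)oxy]methyl}-1,3,5a,6,7,8,9,9a-octahydro-2-benzoxepine-4-carboxylate, trienoyl = acyl group of 24 | CC(C)[C@@H]1CC[C@](O)(COC(=O)/C(CO[Si](C(C)C)(C(C)C)C(C)C)=C/C=C/C(=C)CO[Si](C)(C)C(C)(C)C)[C@H]2C(=O)OCC(C(=O)OCC[Si](C)(C)C)=C[C@@H]12 | intermediate
26 | triethylsilyl ether of 25 (tertiary O–SiEt3) | CC(C)[C@@H]1CC[C@](O[Si](CC)(CC)CC)(COC(=O)/C(CO[Si](C(C)C)(C(C)C)C(C)C)=C/C=C/C(=C)CO[Si](C)(C)C(C)(C)C)[C@H]2C(=O)OCC(C(=O)OCC[Si](C)(C)C)=C[C@@H]12 | intermediate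
27 | Diels–Alder adduct: 26 whose acyl group is (2E)-3-[(1R,6R)-6-acetyl-3-{[(tert-butyldimethylsilyl)oxy]methyl}cyclohex-2-en-1-yl]-2-{[(triisopropylsilyl)oxy]methyl}prop-2-enoyl (acetyl cis to the acrylate arm) | CC(C)[C@@H]1CC[C@](O[Si](CC)(CC)CC)(COC(=O)/C(=C/[C@H]2C=C(CO[Si](C)(C)C(C)(C)C)CC[C@H]2C(C)=O)CO[Si](C(C)C)(C(C)C)C(C)C)[C@H]2C(=O)OCC(C(=O)OCC[Si](C)(C)C)=C[C@@H]12 | intermediate
28 | isopropenyl compound (27 with prop-1-en-2-yl in place of acetyl) | CC(C)[C@@H]1CC[C@](O[Si](CC)(CC)CC)(COC(=O)/C(=C/[C@H]2C=C(CO[Si](C)(C)C(C)(C)C)CC[C@H]2C(C)=C)CO[Si](C(C)C)(C(C)C)C(C)C)[C@H]2C(=O)OCC(C(=O)OCC[Si](C)(C)C)=C[C@@H]12 | intermediate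
29 | fully protected target (28 with isopropyl in place of isopropenyl) | CC(C)[C@@H]1CC[C@](O[Si](CC)(CC)CC)(COC(=O)/C(=C/[C@H]2C=C(CO[Si](C)(C)C(C)(C)C)CC[C@H]2C(C)C)CO[Si](C(C)C)(C(C)C)C(C)C)[C@H]2C(=O)OCC(C(=O)OCC[Si](C)(C)C)=C[C@@H]12 | intermediate
30 | (5aR,6S,9R,9aS)-9-hydroxy-9-{[((2E)-2-(hydroxymethyl)-3-[(1R,6S)-3-(hydroxymethyl)-6-(propan-2-yl)cyclohex-2-en-1-yl]prop-2-enoyl)oxy]methyl}-1-oxo-6-(propan-2-yl)-1,3,5a,6,7,8,9,9a-octahydro-2-benzoxepine-4-carboxylic acid | CC(C)[C@@H]1CC[C@](O)(COC(=O)/C(=C/[C@H]2C=C(CO)CC[C@H]2C(C)C)CO)[C@H]2C(=O)OCC(C(=O)O)=C[C@@H]12 | target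

**Step count and risks**

Total: 21 steps. Longest linear sequence: 15 steps (steps 1, 3–10, 16–21).

Steps most likely to fail:

1. Step 18. The cycloaddition may stall on the ester-deactivated triene, the Lewis acid may be tied up by the many carbonyl and silyl ether oxygens, or the facial sense may be insufficient or reversed. Fallback, setting out from 26 and returning at 27: iminium-ion organocatalysis with a different dienophile. Compound 26 is treated with acrolein 17 and (5S)-5-benzyl-2,2,3-trimethylimidazolidin-4-one hydrochloride (20 mol %) in MeCN/H2O at 23 °C; the benzyl group shields one face of the (E)-iminium ion so that the diene should add to the Si face of the α-carbon in the endo mode, giving the cis formyl adduct F1. MeMgBr in THF at −78 °C adds to the aldehyde only, giving the secondary alcohol F2 (carbinol epimers). Oxidation with DMP (1,1,1-triacetoxy-1,1-dihydro-1,2-benziodoxol-3(1H)-one, NaHCO3, CH2Cl2) gives methyl ketone 27.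

2. Step 16. Slow SN2 opening at the hindered epoxide CH2 may compete with thermal decomposition (polymerisation, self-cycloaddition) of the triene acid. Fallback, setting out from 14 and returning at 25: the epoxide is opened with a heat-stable acid and the triene is built afterwards by olefination. Commercial diethyl (2-hydroxyethyl)phosphonate is silylated (TIPSCl, imidazole) to diethyl [2-(triisopropylsilyloxy)ethyl]phosphonate F3, which is lithiated (LiN(iPr)2, THF, −78 °C) and carboxylated with CO2 to 2-(diethoxyphosphoryl)-3-[(triisopropylsilyl)oxy]propanoic acid F4. Its caesium salt opens epoxide 14 (Cs2CO3, DMF, 80 °C) to the phosphonoacetate ester F5. Horner–Wadsworth–Emmons reaction of F5 with dienal 18 (LiCl, DBU, MeCN, 0 → 23 °C) gives 25, any (2Z) isomer being removed by chromatography.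

3. Step 8. Ozone may also attack the ester-bearing alkene, and in the reduction hydride may attack the wrong aldehyde or add in conjugate fashion. Fallback, setting out from 10 and returning at 13: the two termini are differentiated in the ozonolysis itself. Ozonolysis of 10 in CH2Cl2/MeOH with NaHCO3 at −78 °C, then Ac2O/Et3N, dehydrates the α-methoxy hydroperoxide (the carbonyl oxide should form at the carbon remote from the electron-poor alkene) and gives the aldehyde methyl ester F6. NaBH4/CeCl3·7H2O in MeOH at −78 °C reduces its only aldehyde to the hydroxy methyl ester F7. Me3SnOH in 1,2-dichloroethane at 70 °C cleaves the methyl ester to hydroxy acid 13.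

**Further compounds**

F1 | step 18 | formyl Diels–Alder adduct (27 with CHO in place of acetyl, cis) | CC(C)[C@@H]1CC[C@](O[Si](CC)(CC)CC)(COC(=O)/C(=C/[C@H]2C=C(CO[Si](C)(C)C(C)(C)C)CC[C@H]2C=O)CO[Si](C(C)C)(C(C)C)C(C)C)[C@H]2C(=O)OCC(C(=O)OCC[Si](C)(C)C)=C[C@@H]12
F2 | step 18 | secondary alcohol (27 with CH(OH)CH3 in place of acetyl, carbinol epimers) | CC(C)[C@@H]1CC[C@](O[Si](CC)(CC)CC)(COC(=O)/C(=C/[C@H]2C=C(CO[Si](C)(C)C(C)(C)C)CC[C@H]2C(C)O)CO[Si](C(C)C)(C(C)C)C(C)C)[C@H]2C(=O)OCC(C(=O)OCC[Si](C)(C)C)=C[C@@H]12
F3 | step 16 | diethyl [2-(triisopropylsilyloxy)ethyl]phosphonate | CCOP(=O)(CCO[Si](C(C)C)(C(C)C)C(C)C)OCC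
F4 | step 16 | 2-(diethoxyphosphoryl)-3-[(triisopropylsilyl)oxy]propanoic acid | CCOP(=O)(OCC)C(CO[Si](C(C)C)(C(C)C)C(C)C)C(=O)O
F5 | step 16 | phosphonoacetate ester of the lactone half (25 with the 2-(diethoxyphosphoryl)-3-silyloxypropanoyl group as acyl) | CC(C)[C@@H]1CC[C@](O)(COC(=O)C(CO[Si](C(C)C)(C(C)C)C(C)C)P(=O)(OCC)OCC)[C@H]2C(=O)OCC(C(=O)OCC[Si](C)(C)C)=C[C@@H]12
F6 | step 8 | aldehyde methyl ester (11 with CO2CH3 in place of the ring-bound formyl group) | CC(C)[C@@H]1CC[C@]3(CO3)[C@@H](C(=O)OC)[C@H]1/C=C(\C=O)C(=O)OCC[Si](C)(C)C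
F7 | step 8 | hydroxy methyl ester (methyl ester of 13) | CC(C)[C@@H]1CC[C@]3(CO3)[C@@H](C(=O)OC)[C@H]1/C=C(\CO)C(=O)OCC[Si](C)(C)C
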